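The 3-methoxyflavone is cut across ring C at the C4–C4a and O1–C2 bonds, giving phloroglucinol and a racemic ethyl aroyl(methoxy)acetate that already holds C2, C3 with its methoxy group, C4 and the whole 4-hydroxy-3,5-diprenylphenyl ring B. The key step exploits the threefold symmetry of ring A before annulation: any of its CH carbons can serve as C4a and either flanking hydroxyl as O1, so the 5,7-dihydroxy pattern arises without protection or regiocontrol. One uncatalysed thermal operation acylates that carbon, closes the pyranone and delivers the free target. The keto ester is reached from a dibromobenzoate by MOM protection, double Stille prenylation, crossed Claisen condensation and MOM removal.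

Key step: step 5

Remark: ethyl 3,5-dibromo-4-hydroxybenzoate is assumed to be a catalogue compound. The ethyl benzoate is chosen so that the alkoxide released in step 3 matches the ester of the nucleophile and no mixed methyl/ethyl keto esters can form.
Remark: compounds 8 and 9 are racemic at C2 of the propanoate chain. This centre becomes the sp2 carbon C3 in step 5, and the target is achiral.

Step 1
Reactants: 1 ethyl 3,5-dibromo-4-hydroxybenzoate
Product: 2 ethyl 3,5-dibromo-4-(methoxymethoxy)benzoate
Conditions: MOMCl (1.5 equiv), K2CO3 (2 equiv), acetone, 0 °C → rt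
Reagents that add atoms: chloromethyl methyl ether, COCCl
Why: Williamson-type O-alkylation (MOM ether formation), in which the acidic 2,6-dibromophenol is deprotonated by carbonate and the phenoxide displaces chloride from the very reactive chloromethyl ether while the ethyl ester is untouched.

Step 2
Reactants: 2 ethyl 3,5-dibromo-4-(methoxymethoxy)benzoate; 3 tributyl(3-methylbut-2-enyl)stannane (2.6 equiv)
Product: 5 ethyl 4-(methoxymethoxy)-3,5-bis(3-methylbut-2-enyl)benzoate, via monoprenyl bromide 4 (not isolated)
Conditions: Pd(PPh3)4 (5–10 mol %), DMF, 100 °C, Ar; chromatography on K2CO3-doped silica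
Reagents that add atoms: none
Why: Twofold Stille cross-coupling, in which each C–Br bond (activated by the para ester) adds oxidatively to zerovalent palladium, the prenyl group is transferred from tin, and reductive elimination at the less hindered primary allyl terminus should give the linear prenyl arene with ester and MOM ether inert.

Step 3
Reactants: 5 ethyl 4-(methoxymethoxy)-3,5-bis(3-methylbut-2-enyl)benzoate; 6 ethyl methoxyacetate
Product: 8 ethyl 2-methoxy-3-[4-(methoxymethoxy)-3,5-bis(3-methylbut-2-enyl)phenyl]-3-oxopropanoate (racemic), via lithium enolate 7 (not isolated)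
Conditions: 6 (2.6 equiv), LiN(iPr)2 (2.5 equiv), THF, −78 °C; then 5, −78 → −20 °C; AcOH quench
Reagents that add atoms: none
Why: Crossed Claisen condensation, in which the preformed ester enolate adds to the non-enolisable benzoate, ethoxide leaves, and deprotonation of the new keto ester by the second equivalent of enolate drives the reaction, while the slight excess of 6 over amide base leaves no free amide to attack the benzylic-allylic CH2 groups.

Step 4
Reactants: 8 ethyl 2-methoxy-3-[4-(methoxymethoxy)-3,5-bis(3-methylbut-2-enyl)phenyl]-3-oxopropanoate (racemic)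
Product: 9 ethyl 3-[4-hydroxy-3,5-bis(3-methylbut-2-enyl)phenyl]-2-methoxy-3-oxopropanoate (racemic)
Conditions: aq. HCl (ca. 1 M final), EtOH, rt → 40 °C, monitored and stopped at full conversion
Reagents that add atoms: none
Why: Acid-catalysed acetal hydrolysis (MOM cleavage) of a doubly ortho-substituted aryl MOM ether, which should proceed under dilute acid too mild to protonate the trisubstituted alkenes or hydrolyse the keto ester, with ethanol as solvent making any ester exchange degenerate.

Step 5
Reactants: 9 ethyl 3-[4-hydroxy-3,5-bis(3-methylbut-2-enyl)phenyl]-2-methoxy-3-oxopropanoate (racemic); 10 phloroglucinol (benzene-1,3,5-triol, anhydrous, 2.5 equiv)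
Product: 13 5,7-dihydroxy-2-[4-hydroxy-3,5-bis(3-methylbut-2-enyl)phenyl]-3-methoxychromen-4-one (target), via acylketene 11 (not isolated), via diketone 12 (not isolated)
Conditions: neat melt, Ar sweep, microwave, 240 °C, 5–10 min; aqueous wash to remove excess 10
Reagents that add atoms: none
Why: This is the Mentzer thermal pyrone synthesis, a known annulation of phloroglucinol with aroylacetates (α-substituted ones included), applied here to an α-methoxy ester with a prenylated ring B. On heating, 9 loses ethanol, most plausibly through aroyl(methoxy)ketene 11 (an aryl ester formed by transesterification with 10 would lead to the same place), and a ring A carbon, activated by two ortho and one para hydroxyl, attacks the acyl carbon to form the C4–C4a bond and give 1,3-diketone 12. The hydroxyl ortho to the new acyl group then adds to the aryl ketone (6-exo-trig hemiketal formation) and loss of water forms the O1–C2 bond and the C2=C3 double bond, closing ring C. No stereocentre is created, and the racemic centre of 9 ends as the sp2 carbon C3. The step needs chromone rather than coumarin formation and one rather than two annulations: the absence of acid disfavours the Pechmann pathway so the ester carbon, not the ketone, bonds to the ring, the symmetry of 10 makes all sites equivalent, and the excess of 10 together with the deactivating acyl group suppresses a second annulation. Short neutral heating with removal of ethanol and water is expected to spare the prenyl groups and the hindered C4' hydroxyl.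

Compound list
1 | ethyl 3,5-dibromo-4-hydroxybenzoate | CCOC(=O)c1cc(Br)c(O)c(Br)c1 | starting material
2 | ethyl 3,5-dibromo-4-(methoxymethoxy)benzoate | CCOC(=O)c1cc(Br)c(OCOC)c(Br)c1 | intermediate
3 | tributyl(3-methylbut-2-enyl)stannane | CCCC[Sn](CCCC)(CCCC)CC=C(C)C | starting material
4 | ethyl 3-bromo-4-(methoxymethoxy)-5-(3-methylbut-2-enyl)benzoate (not isolated) | CCOC(=O)c1cc(Br)c(OCOC)c(CC=C(C)C)c1 | intermediate
5 | ethyl 4-(methoxymethoxy)-3,5-bis(3-methylbut-2-enyl)benzoate | CCOC(=O)c1cc(CC=C(C)C)c(OCOC)c(CC=C(C)C)c1 | intermediate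
6 | ethyl methoxyacetate | CCOC(=O)COC | starting material
7 | lithium enolate of ethyl methoxyacetate (not isolated, geometry not defined) | CCOC(O[Li])=COC | intermediate
8 | ethyl 2-methoxy-3-[4-(methoxymethoxy)-3,5-bis(3-methylbut-2-enyl)phenyl]-3-oxopropanoate (racemic) | CCOC(=O)C(OC)C(=O)c1cc(CC=C(C)C)c(OCOC)c(CC=C(C)C)c1 | intermediate
9 | ethyl 3-[4-hydroxy-3,5-bis(3-methylbut-2-enyl)phenyl]-2-methoxy-3-oxopropanoate (racemic) | CCOC(=O)C(OC)C(=O)c1cc(CC=C(C)C)c(O)c(CC=C(C)C)c1 | intermediate
10 | phloroglucinol (benzene-1,3,5-triol) | Oc1cc(O)cc(O)c1 | starting material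
11 | 3-[4-hydroxy-3,5-bis(3-methylbut-2-enyl)phenyl]-2-methoxy-3-oxoprop-1-en-1-one, the aroyl(methoxy)ketene (not isolated) | COC(=C=O)C(=O)c1cc(CC=C(C)C)c(O)c(CC=C(C)C)c1 | intermediate
12 | 1-[4-hydroxy-3,5-bis(3-methylbut-2-enyl)phenyl]-2-methoxy-3-(2,4,6-trihydroxyphenyl)propane-1,3-dione (racemic, not isolated) | COC(C(=O)c1c(O)cc(O)cc1O)C(=O)c1cc(CC=C(C)C)c(O)c(CC=C(C)C)c1 | intermediate
13 | 5,7-dihydroxy-2-[4-hydroxy-3,5-bis(3-methylbut-2-enyl)phenyl]-3-methoxychromen-4-one | COc1c(-c2cc(CC=C(C)C)c(O)c(CC=C(C)C)c2)oc2cc(O)cc(O)c2c1=O | target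

Total step count: 5
Longest linear sequence: 5 steps (1 → 2 → 5 → 8 → 9 → 13)

Steps most likely to fail

Step 5. The water released could hydrolyse the ester, with loss of CO2 following, or a prenyl group could close onto the C4' hydroxyl in the hot phenolic melt, either process outrunning the annulation. The fallback builds ring C by a Baker–Venkataraman sequence. It sets out from ester 5 and phloroglucinol 10 and comes back to the route at diketone 12, which closes to 13 under the final conditions. Ester 5 is saponified (LiOH, THF/EtOH/H2O, 50 °C) to 4-(methoxymethoxy)-3,5-bis(3-methylbut-2-enyl)benzoic acid F1. In parallel, a Hoesch reaction of 10 with methoxyacetonitrile (ZnCl2, HCl gas, Et2O, 0 °C) should precipitate 2-methoxy-1-(2,4,6-trihydroxyphenyl)ethaniminium chloride F2, which is hydrolysed in boiling water to 2-methoxy-1-(2,4,6-trihydroxyphenyl)ethanone F3. Protection with MOMCl (2.2 equiv) and iPr2NEt in CH2Cl2 leaves the chelated hydroxyl free and gives 1-[2-hydroxy-4,6-bis(methoxymethoxy)phenyl]-2-methoxyethanone F4. Esterification of F4 with F1 (EDC·HCl, DMAP, CH2Cl2) gives 2-(methoxyacetyl)-3,5-bis(methoxymethoxy)phenyl 4-(methoxymethoxy)-3,5-bis(3-methylbut-2-enyl)benzoate F5. Enolisation with LiN(SiMe3)2 in THF (−20 °C → rt) should move the aroyl group from oxygen to carbon, giving 1-[2-hydroxy-4,6-bis(methoxymethoxy)phenyl]-2-methoxy-3-[4-(methoxymethoxy)-3,5-bis(3-methylbut-2-enyl)phenyl]propane-1,3-dione F6. Dilute HCl in methanol at 40–50 °C then removes the three MOM groups to give 12 and cyclodehydrates it to 13.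

Step 2. Allyl transposition on palladium could lead to bond formation through the tertiary terminus, or the sequence could stall after the first coupling. The fallback sets out from dibromide 2 and comes back at 5. A double Stille coupling with allyltributylstannane (Pd(PPh3)4, DMF, 100 °C), which has no regiochemical ambiguity, gives ethyl 4-(methoxymethoxy)-3,5-bis(prop-2-enyl)benzoate F7. Twofold cross-metathesis with 2-methylbut-2-ene (used in large excess, second-generation Grubbs catalyst, CH2Cl2, 40 °C) then converts both allyl groups into prenyl groups and gives 5.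

Step 3. Acylation of the stabilised α-alkoxy enolate by the electron-rich benzoate could be slow, so that enolate decomposition on warming wins and conversion stays low. The fallback replaces the Claisen condensation by an aldol addition and oxidation; it sets out from ester 5 and comes back at 8. Reduction with iBu2AlH (CH2Cl2, −78 °C) gives [4-(methoxymethoxy)-3,5-bis(3-methylbut-2-enyl)phenyl]methanol F8. Oxidation with MnO2 (CH2Cl2, rt) gives 4-(methoxymethoxy)-3,5-bis(3-methylbut-2-enyl)benzaldehyde F9. Addition of lithium enolate 7 (THF, −78 °C) gives ethyl 3-hydroxy-2-methoxy-3-[4-(methoxymethoxy)-3,5-bis(3-methylbut-2-enyl)phenyl]propanoate F10 as a mixture of racemic diastereomers. Oxidation of the benzylic alcohol with Dess–Martin periodinane (NaHCO3, CH2Cl2, 0 °C → rt) converges on 8.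

Further compounds
F1 | step 5 | 4-(methoxymethoxy)-3,5-bis(3-methylbut-2-enyl)benzoic acid | COCOc1c(CC=C(C)C)cc(C(=O)O)cc1CC=C(C)C
F2 | step 5 | 2-methoxy-1-(2,4,6-trihydroxyphenyl)ethaniminium chloride | COCC(=[NH2+])c1c(O)cc(O)cc1O.[Cl-]
F3 | step 5 | 2-methoxy-1-(2,4,6-trihydroxyphenyl)ethanone | COCC(=O)c1c(O)cc(O)cc1O
F4 | step 5 | 1-[2-hydroxy-4,6-bis(methoxymethoxy)phenyl]-2-methoxyethanone | COCC(=O)c1c(O)cc(OCOC)cc1OCOC
F5 | step 5 | 2-(methoxyacetyl)-3,5-bis(methoxymethoxy)phenyl 4-(methoxymethoxy)-3,5-bis(3-methylbut-2-enyl)benzoate | COCC(=O)c1c(OC(=O)c2cc(CC=C(C)C)c(OCOC)c(CC=C(C)C)c2)cc(OCOC)cc1OCOC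
F6 | step 5 | 1-[2-hydroxy-4,6-bis(methoxymethoxy)phenyl]-2-methoxy-3-[4-(methoxymethoxy)-3,5-bis(3-methylbut-2-enyl)phenyl]propane-1,3-dione (racemic) | COC(C(=O)c1c(O)cc(OCOC)cc1OCOC)C(=O)c1cc(CC=C(C)C)c(OCOC)c(CC=C(C)C)c1
F7 | step 2 | ethyl 4-(methoxymethoxy)-3,5-bis(prop-2-enyl)benzoate | CCOC(=O)c1cc(CC=C)c(OCOC)c(CC=C)c1
F8 | step 3 | [4-(methoxymethoxy)-3,5-bis(3-methylbut-2-enyl)phenyl]methanol | COCOc1c(CC=C(C)C)cc(CO)cc1CC=C(C)C
F9 | step 3 | 4-(methoxymethoxy)-3,5-bis(3-methylbut-2-enyl)benzaldehyde | COCOc1c(CC=C(C)C)cc(C=O)cc1CC=C(C)C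
F10 | step 3 | ethyl 3-hydroxy-2-methoxy-3-[4-(methoxymethoxy)-3,5-bis(3-methylbut-2-enyl)phenyl]propanoate (mixture of racemic diastereomers) | CCOC(=O)C(OC)C(O)c1cc(CC=C(C)C)c(OCOC)c(CC=C(C)C)c1
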